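**Plan**

- Retrosynthesis: the formyl C–C bond on ring B and the three O-protecting groups are removed first. Ring A (methyl benzoate numbering: C1 ester, C2 methyl, C3 aryloxy, C4 OH, C5 methyl, C6 OH) is then cut at C1–C2, C3–C4, C4–C5 and C6–C1, and the enol ether C–O bond at C3 last.
- Enabling feature: ring A is a fully substituted resorcinol whose hydroxyl carbons C4 and C6 flank methyl carbon C5, with ester carbon C1 para to C4 and C4 next to ether carbon C3. C4–C1–C2–C3 therefore maps onto a vinylketene and C5–C6 onto 1-siloxypropyne.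
- Forward order: ring B is completed first from orsellinic acid (benzyl ester, chlorine, methyl ether). Its free phenol is vinylated with a 3-bromomethacrylate, and the chain is extended to a β-keto ester and diazotised.
- Ring A then closes on the ether oxygen in one photochemical and thermal operation with triisopropylsiloxypropyne. Desilylation, formylation of ring B and BCl3 deprotection finish the route.
- Stereochemistry: the target has no stereocentre. The only stereo-element on the way, the (E) enol ether, is erased when ring A aromatises.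

Key step: step 10

Remark on the chemistry: the ring-B carboxyl is carried as a benzyl ester and the acrylate as a tert-butyl ester so that acid (step 6) and BCl3 (step 13) unmask them independently. Enol ethers are drawn (E) as the expected major isomers, and their geometry has no influence on the outcome. 1-Propynyllithium is taken as purchased.

Step 1
Reactants: 1 orsellinic acid (2,4-dihydroxy-6-methylbenzoic acid)
Product: 2 benzyl 2,4-dihydroxy-6-methylbenzoate
Conditions: BnBr, KHCO3, DMF, 25–40 °C
Reagents that add atoms: benzyl bromide, BrCc1ccccc1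
Why: SN2 alkylation of the carboxylate, the only group that hydrogencarbonate deprotonates, gives the ester with both phenols free; the benzyl ester is chosen because it resists TiCl4 in step 12 and is dealkylated by BCl3 in step 13.

Step 2
Reactants: 2 benzyl 2,4-dihydroxy-6-methylbenzoate
Product: 3 benzyl 3-chloro-4,6-dihydroxy-2-methylbenzoate
Conditions: SO2Cl2 (1 equiv), Et2O, 0 °C
Reagents that add atoms: sulfuryl chloride, O=S(=O)(Cl)Cl
Why: Electrophilic aromatic chlorination of 2,4-dihydroxybenzoates with sulfuryl chloride is expected to go mainly to C5 of 2 (para to the chelated 2-hydroxyl, ortho to the free 4-hydroxyl), and the minor isomer chlorinated between the hydroxyls would be removed by crystallisation or chromatography.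

Step 3
Reactants: 3 benzyl 3-chloro-4,6-dihydroxy-2-methylbenzoate
Product: 4 benzyl 3-chloro-6-hydroxy-4-methoxy-2-methylbenzoate
Conditions: MeI (1 equiv), K2CO3, acetone, 25–40 °C
Reagents that add atoms: iodomethane, CI
Why: Williamson etherification should be selective for the 4-hydroxyl, which is made more acidic by the adjacent chlorine, whereas the 6-hydroxyl is held in a hydrogen bond to the ester carbonyl.

Step 4
Reactants: 5 tert-butyl methacrylate
Product: 7 tert-butyl (2E)-3-bromo-2-methylprop-2-enoate, via dibromide 6 (not isolated)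
Conditions: Br2, CH2Cl2, 0 °C; then DBU, 0 → 25 °C
Reagents that add atoms: bromine, BrBr
Why: Bromine addition to the alkene followed by E2 dehydrobromination, in which the base removes a hydrogen of the CH2Br group and the tertiary bromide leaves, should give the conjugated vinyl bromide mainly as the (E) isomer.

Step 5
Reactants: 4 benzyl 3-chloro-6-hydroxy-4-methoxy-2-methylbenzoate; 7 tert-butyl (2E)-3-bromo-2-methylprop-2-enoate
Product: 8 benzyl 6-{[(1E)-3-tert-butoxy-2-methyl-3-oxoprop-1-en-1-yl]oxy}-3-chloro-4-methoxy-2-methylbenzoate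
Conditions: Cs2CO3, DMF, 60 °C
Reagents that add atoms: none
Why: Vinylic nucleophilic substitution by addition–elimination: the caesium phenoxide adds to the β-carbon of the bromoacrylate and the ester enolate expels bromide, giving the aryl vinyl ether in the thermodynamically preferred (E) geometry.

Step 6
Reactants: 8 benzyl 6-{[(1E)-3-tert-butoxy-2-methyl-3-oxoprop-1-en-1-yl]oxy}-3-chloro-4-methoxy-2-methylbenzoate
Product: 9 (2E)-3-[2-(benzyloxycarbonyl)-4-chloro-5-methoxy-3-methylphenoxy]-2-methylprop-2-enoic acid
Conditions: CF3CO2H, CH2Cl2, 25 °C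
Reagents that add atoms: none
Why: Acidolysis of the tert-butyl ester (loss of isobutene) frees the acrylic acid without touching the benzyl ester, the aryl methyl ether or the electron-poor enol ether, and avoids hydroxide, which could displace the aryloxide by conjugate addition–elimination.

Step 7
Reactants: 9 (2E)-3-[2-(benzyloxycarbonyl)-4-chloro-5-methoxy-3-methylphenoxy]-2-methylprop-2-enoic acid; 10 potassium methyl malonate
Product: 13 methyl (4E)-5-[2-(benzyloxycarbonyl)-4-chloro-5-methoxy-3-methylphenoxy]-4-methyl-3-oxopent-4-enoate, via acyl imidazolide 11 (not isolated), via acylmalonate half-ester 12 (not isolated)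
Conditions: 1,1'-carbonyldiimidazole, THF, 25 °C; then 10, MgCl2, Et3N, MeCN, 25–40 °C; aq. HCl
Reagents that add atoms: none
Why: Masamune–Brooks-type homologation: the acyl imidazolide C-acylates the magnesium enolate of the malonate half-ester and the adduct loses CO2 to give the β-keto ester, attack at the activated acyl carbon being preferred because the β-carbon is deactivated by the aryloxy donor and shielded by the α-methyl group.

Step 8
Reactants: 13 methyl (4E)-5-[2-(benzyloxycarbonyl)-4-chloro-5-methoxy-3-methylphenoxy]-4-methyl-3-oxopent-4-enoate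
Product: 14 benzyl 3-chloro-6-{[(1E)-4-diazo-5-methoxy-2-methyl-3,5-dioxopent-1-en-1-yl]oxy}-4-methoxy-2-methylbenzoate
Conditions: 4-acetamidobenzenesulfonyl azide, Et3N, MeCN, 0 → 25 °C
Reagents that add atoms: 4-acetamidobenzenesulfonyl azide, CC(=O)Nc1ccc(cc1)S(=O)(=O)N=[N+]=[N-]
Why: Regitz diazo transfer to the doubly activated methylene of a β-keto ester is reliable under amine base and leaves both esters and the enol ether untouched.

Step 9
Reactants: 15 1-propynyllithium
Product: 17 triisopropyl(prop-1-yn-1-yloxy)silane, via lithium propynolate 16 (not isolated)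
Conditions: LiOO-t-Bu (from t-BuOOH and LiN(SiMe3)2), THF, −78 → 0 °C; then i-Pr3SiCl, −78 → 25 °C
Reagents that add atoms: tert-butyl hydroperoxide, CC(C)(C)OO; chlorotriisopropylsilane, CC(C)[Si](Cl)(C(C)C)C(C)C
Why: Oxidation of a lithium acetylide by lithium tert-butyl peroxide (oxygen transfer with loss of tert-butoxide) gives the ynolate, which the bulky chlorosilane silylates on oxygen, the established entry to triisopropylsiloxyalkynes.

Step 10
Reactants: 14 benzyl 3-chloro-6-{[(1E)-4-diazo-5-methoxy-2-methyl-3,5-dioxopent-1-en-1-yl]oxy}-4-methoxy-2-methylbenzoate; 17 triisopropyl(prop-1-yn-1-yloxy)silane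
Product: 22 methyl 3-[2-(benzyloxycarbonyl)-4-chloro-5-methoxy-3-methylphenoxy]-4-hydroxy-2,5-dimethyl-6-[(triisopropylsilyl)oxy]benzoate, via vinylketene 18 (not isolated), via cyclobutenone 19 (not isolated), via dienylketene 20 (not isolated), via cyclohexadienone 21 (not isolated)
Conditions: 17 (3 equiv), hν (300 nm), ClCH2CH2Cl, 25 °C; then 80 °C
Reagents that add atoms: none
Why: Proposed new method: excitation of 14 should expel N2 with a 1,2-shift of the alkenyl group (the acyl substituent, not the methoxy group, migrates in 2-diazo-3-keto esters) to give the ester-substituted vinylketene 18, whose carbonyl carbon is attacked by the nucleophilic methyl-bearing carbon of the siloxyalkyne, so that (2+2) closure gives the 3-siloxycyclobutenone 19 with the regiochemistry fixed by the polarised alkyne. The closest known reaction is the Danheiser benzannulation of α-diazo ketones with triisopropylsiloxyalkynes in its photo-Wolff form, which has relied on vinylketenes carrying hydrogen at the ketene α-carbon, so the ester-bearing ketene is the untested element. On warming, 19 should open reversibly by four-electron conrotatory cleavage to dienylketene 20, and ring A closes by six-electron disrotatory electrocyclisation between the ketene carbon and the aryloxy-bearing vinyl terminus, after which dienone 21 tautomerises to the phenol. No stereocentre is created, because the quaternary carbon of 19 is lost on ring opening and the enol ether geometry disappears on aromatisation. The step needs (2+2) addition at the ketene C=C in preference to hetero-(4+2) addition across the ketene and its ester carbonyl, and carbon in preference to oxygen closure of 20; both are expected because an ester carbonyl is a poor heterodiene terminus (alkoxycarbonylketenes add to imines by (2+2)), the cyclobutenone opening is reversible, and only the all-carbon closure ends in an aromatic ring. An excess of the alkyne keeps the ketene from acylating the product phenol.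

Step 11
Reactants: 22 methyl 3-[2-(benzyloxycarbonyl)-4-chloro-5-methoxy-3-methylphenoxy]-4-hydroxy-2,5-dimethyl-6-[(triisopropylsilyl)oxy]benzoate
Product: 23 methyl 3-[2-(benzyloxycarbonyl)-4-chloro-5-methoxy-3-methylphenoxy]-4,6-dihydroxy-2,5-dimethylbenzoate
Conditions: Bu4NF, AcOH, THF, 0 °C
Reagents that add atoms: none
Why: Fluoride-induced cleavage of the aryl silyl ether, with acetic acid buffering the phenoxide so that it does not attack the neighbouring benzyl ester.

Step 12
Reactants: 23 methyl 3-[2-(benzyloxycarbonyl)-4-chloro-5-methoxy-3-methylphenoxy]-4,6-dihydroxy-2,5-dimethylbenzoate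
Product: 24 methyl 3-[2-(benzyloxycarbonyl)-4-chloro-6-formyl-5-methoxy-3-methylphenoxy]-4,6-dihydroxy-2,5-dimethylbenzoate
Conditions: Cl2CHOMe, TiCl4 (excess), CH2Cl2, −20 → 0 °C; aq. HCl
Reagents that add atoms: dichloromethyl methyl ether, COC(Cl)Cl; water, O
Why: Rieche formylation (Friedel–Crafts attack of the chloro(methoxy)methyl cation, hydrolysis on work-up): ring A carries no hydrogen and the benzyl phenyl ring is not activated, so the electrophile should enter ring B at its one C–H, which lies ortho to both the methoxy and the aryloxy oxygen and meta to the ester and the chlorine.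

Step 13
Reactants: 24 methyl 3-[2-(benzyloxycarbonyl)-4-chloro-6-formyl-5-methoxy-3-methylphenoxy]-4,6-dihydroxy-2,5-dimethylbenzoate
Product: 25 3-chloro-6-[2,4-dihydroxy-5-(methoxycarbonyl)-3,6-dimethylphenoxy]-5-formyl-4-hydroxy-2-methylbenzoic acid (CNP0210944.0)
Conditions: BCl3 (excess), CH2Cl2, −78 → 0 °C; then H2O
Reagents that add atoms: none
Why: Lewis-acid dealkylation: BCl3 chelated between the new aldehyde and the adjacent methoxy oxygen cleaves that methyl ether, and chloride attack at the benzylic carbon of the boron-complexed benzyl ester frees the acid, while the methyl ester of ring A and the diaryl ether are expected to survive at or below 0 °C.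

**Compound list**

1 | orsellinic acid (2,4-dihydroxy-6-methylbenzoic acid) | Cc1cc(O)cc(O)c1C(=O)O | starting material
2 | benzyl 2,4-dihydroxy-6-methylbenzoate | Cc1cc(O)cc(O)c1C(=O)OCc2ccccc2 | intermediate
3 | benzyl 3-chloro-4,6-dihydroxy-2-methylbenzoate | Cc1c(Cl)c(O)cc(O)c1C(=O)OCc2ccccc2 | intermediate
4 | benzyl 3-chloro-6-hydroxy-4-methoxy-2-methylbenzoate | Cc1c(Cl)c(OC)cc(O)c1C(=O)OCc2ccccc2 | intermediate
5 | tert-butyl methacrylate (tert-butyl 2-methylprop-2-enoate) | C=C(C)C(=O)OC(C)(C)C | starting material
6 | tert-butyl 2,3-dibromo-2-methylpropanoate (racemic) | CC(Br)(CBr)C(=O)OC(C)(C)C | intermediate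
7 | tert-butyl (2E)-3-bromo-2-methylprop-2-enoate | CC(C)(C)OC(=O)/C(C)=C/Br | intermediate
8 | benzyl 6-{[(1E)-3-tert-butoxy-2-methyl-3-oxoprop-1-en-1-yl]oxy}-3-chloro-4-methoxy-2-methylbenzoate | CC(C)(C)OC(=O)/C(C)=C/Oc1cc(OC)c(Cl)c(C)c1C(=O)OCc2ccccc2 | intermediate
9 | (2E)-3-[2-(benzyloxycarbonyl)-4-chloro-5-methoxy-3-methylphenoxy]-2-methylprop-2-enoic acid | OC(=O)/C(C)=C/Oc1cc(OC)c(Cl)c(C)c1C(=O)OCc2ccccc2 | intermediate
10 | potassium methyl malonate (potassium 3-methoxy-3-oxopropanoate) | COC(=O)CC(=O)[O-].[K+] | starting material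
11 | benzyl 3-chloro-6-{[(1E)-3-(imidazol-1-yl)-2-methyl-3-oxoprop-1-en-1-yl]oxy}-4-methoxy-2-methylbenzoate (acyl imidazolide) | O=C(/C(C)=C/Oc1cc(OC)c(Cl)c(C)c1C(=O)OCc2ccccc2)n3ccnc3 | intermediate
12 | (4E)-5-[2-(benzyloxycarbonyl)-4-chloro-5-methoxy-3-methylphenoxy]-2-(methoxycarbonyl)-4-methyl-3-oxopent-4-enoic acid (present as its magnesium chelate) | COC(=O)C(C(=O)O)C(=O)/C(C)=C/Oc1cc(OC)c(Cl)c(C)c1C(=O)OCc2ccccc2 | intermediate
13 | methyl (4E)-5-[2-(benzyloxycarbonyl)-4-chloro-5-methoxy-3-methylphenoxy]-4-methyl-3-oxopent-4-enoate | COC(=O)CC(=O)/C(C)=C/Oc1cc(OC)c(Cl)c(C)c1C(=O)OCc2ccccc2 | intermediate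
14 | benzyl 3-chloro-6-{[(1E)-4-diazo-5-methoxy-2-methyl-3,5-dioxopent-1-en-1-yl]oxy}-4-methoxy-2-methylbenzoate | COC(=O)C(=[N+]=[N-])C(=O)/C(C)=C/Oc1cc(OC)c(Cl)c(C)c1C(=O)OCc2ccccc2 | intermediate
15 | 1-propynyllithium | CC#C[Li] | starting material
16 | lithium prop-1-yn-1-olate | CC#C[O-].[Li+] | intermediate
17 | triisopropyl(prop-1-yn-1-yloxy)silane | CC#CO[Si](C(C)C)(C(C)C)C(C)C | intermediate
18 | methyl (3E)-4-[2-(benzyloxycarbonyl)-4-chloro-5-methoxy-3-methylphenoxy]-3-methyl-2-(oxomethylidene)but-3-enoate (vinylketene) | COC(=O)C(=C=O)/C(C)=C/Oc1cc(OC)c(Cl)c(C)c1C(=O)OCc2ccccc2 | intermediate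
19 | methyl 1-{(1E)-1-[2-(benzyloxycarbonyl)-4-chloro-5-methoxy-3-methylphenoxy]prop-1-en-2-yl}-3-methyl-4-oxo-2-[(triisopropylsilyl)oxy]cyclobut-2-ene-1-carboxylate (racemic) | COC(=O)C1(/C(C)=C/Oc2cc(OC)c(Cl)c(C)c2C(=O)OCc3ccccc3)C(=O)C(C)=C1O[Si](C(C)C)(C(C)C)C(C)C | intermediate
20 | methyl (2Z)-2-{(1E)-1-[2-(benzyloxycarbonyl)-4-chloro-5-methoxy-3-methylphenoxy]prop-1-en-2-yl}-4-methyl-5-oxo-3-[(triisopropylsilyl)oxy]penta-2,4-dienoate (dienylketene) | COC(=O)/C(=C(\O[Si](C(C)C)(C(C)C)C(C)C)C(C)=C=O)/C(C)=C/Oc1cc(OC)c(Cl)c(C)c1C(=O)OCc2ccccc2 | intermediate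
21 | methyl 3-[2-(benzyloxycarbonyl)-4-chloro-5-methoxy-3-methylphenoxy]-2,5-dimethyl-4-oxo-6-[(triisopropylsilyl)oxy]cyclohexa-1,5-diene-1-carboxylate (racemic) | COC(=O)C1=C(C)C(Oc2cc(OC)c(Cl)c(C)c2C(=O)OCc3ccccc3)C(=O)C(C)=C1O[Si](C(C)C)(C(C)C)C(C)C | intermediate
22 | methyl 3-[2-(benzyloxycarbonyl)-4-chloro-5-methoxy-3-methylphenoxy]-4-hydroxy-2,5-dimethyl-6-[(triisopropylsilyl)oxy]benzoate | COC(=O)c1c(C)c(Oc2cc(OC)c(Cl)c(C)c2C(=O)OCc3ccccc3)c(O)c(C)c1O[Si](C(C)C)(C(C)C)C(C)C | intermediate
23 | methyl 3-[2-(benzyloxycarbonyl)-4-chloro-5-methoxy-3-methylphenoxy]-4,6-dihydroxy-2,5-dimethylbenzoate | COC(=O)c1c(C)c(Oc2cc(OC)c(Cl)c(C)c2C(=O)OCc3ccccc3)c(O)c(C)c1O | intermediate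
24 | methyl 3-[2-(benzyloxycarbonyl)-4-chloro-6-formyl-5-methoxy-3-methylphenoxy]-4,6-dihydroxy-2,5-dimethylbenzoate | COC(=O)c1c(C)c(Oc2c(C=O)c(OC)c(Cl)c(C)c2C(=O)OCc3ccccc3)c(O)c(C)c1O | intermediate
25 | 3-chloro-6-[2,4-dihydroxy-5-(methoxycarbonyl)-3,6-dimethylphenoxy]-5-formyl-4-hydroxy-2-methylbenzoic acid (CNP0210944.0) | COC(=O)c1c(C)c(Oc2c(C=O)c(O)c(Cl)c(C)c2C(=O)O)c(O)c(C)c1O | target

**Step count and risks**

Total: 13 steps. Longest linear sequence: 11 steps (steps 1, 2, 3, 5, 6, 7, 8, 10, 11, 12, 13).

Steps most likely to fail: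

1. Step 10 (proposed new method). The ketene may be diverted into hetero-(4+2) addition with the alkyne or into oxygen closure of the ring-opened ketene onto the ester carbonyl, or the photogenerated carbene may be trapped by the alkyne before rearrangement. The fallback sets out from phenol 4 and returns at 23, making the diaryl ether by known coupling chemistry with ring A brought in preformed. Commercial methyl 2,4-dihydroxy-3,6-dimethylbenzoate would be iodinated at its only free ring position with N-iodosuccinimide to give methyl 2,4-dihydroxy-5-iodo-3,6-dimethylbenzoate F1. Both hydroxyls would be protected as methoxymethyl ethers (MOMCl, NaH, DMF) to give methyl 5-iodo-2,4-bis(methoxymethoxy)-3,6-dimethylbenzoate F2. Ullmann ether coupling of F2 with 4 (CuI, picolinic acid, K3PO4, DMSO, 90 °C) would give methyl 3-[2-(benzyloxycarbonyl)-4-chloro-5-methoxy-3-methylphenoxy]-4,6-bis(methoxymethoxy)-2,5-dimethylbenzoate F3. HCl in MeOH/THF would then remove the two acetals and deliver 23.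

2. Step 12. Substitution at a carbon flanked by two oxygens and deactivated by the meta ester and chlorine may be sluggish, leaving room for O-formylation of the ring-A phenols or Lewis-acid-induced lactonisation onto the benzyl ester. The fallback sets out from 23 and returns at 25, reversing the order so that a free phenol directs the formylation. BBr3 in CH2Cl2 (−78 → 0 °C) would cleave the ring-B methyl ether and the benzyl ester to give 3-chloro-6-[2,4-dihydroxy-5-(methoxycarbonyl)-3,6-dimethylphenoxy]-4-hydroxy-2-methylbenzoic acid F4. Magnesium-mediated ortho-formylation of the ring-B phenol (MgCl2, Et3N, paraformaldehyde, THF, reflux) can only occur at the same carbon, since the other ortho position carries chlorine and ring A has no free position, and would give 25 directly.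

3. Step 5. Addition–elimination at the α-methylated, only ester-activated bromoalkene by a chelated, ortho-substituted phenoxide may be slow and stop at partial conversion. The fallback sets out from 4 and returns at 9, moving the acceptor to the aldehyde oxidation level. Methacrolein would be brominated (Br2, CH2Cl2, 0 °C) to 2,3-dibromo-2-methylpropanal F5 and dehydrobrominated with Et3N to (2E)-3-bromo-2-methylprop-2-enal F6, a much stronger acceptor. Phenol 4 with K2CO3 in MeCN at 25 °C would give benzyl 3-chloro-4-methoxy-2-methyl-6-{[(1E)-2-methyl-3-oxoprop-1-en-1-yl]oxy}benzoate F7. Pinnick oxidation (NaClO2, NaH2PO4, 2-methylbut-2-ene, t-BuOH/H2O) would convert F7 into acid 9.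

Further compounds
F1 | step 10 | methyl 2,4-dihydroxy-5-iodo-3,6-dimethylbenzoate | COC(=O)c1c(C)c(I)c(O)c(C)c1O
F2 | step 10 | methyl 5-iodo-2,4-bis(methoxymethoxy)-3,6-dimethylbenzoate | COCOc1c(C)c(OCOC)c(I)c(C)c1C(=O)OC
F3 | step 10 | methyl 3-[2-(benzyloxycarbonyl)-4-chloro-5-methoxy-3-methylphenoxy]-4,6-bis(methoxymethoxy)-2,5-dimethylbenzoate | COCOc1c(C)c(OCOC)c(Oc2cc(OC)c(Cl)c(C)c2C(=O)OCc3ccccc3)c(C)c1C(=O)OC
F4 | step 12 | 3-chloro-6-[2,4-dihydroxy-5-(methoxycarbonyl)-3,6-dimethylphenoxy]-4-hydroxy-2-methylbenzoic acid | COC(=O)c1c(C)c(Oc2cc(O)c(Cl)c(C)c2C(=O)O)c(O)c(C)c1O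
F5 | step 5 | 2,3-dibromo-2-methylpropanal (racemic) | CC(Br)(CBr)C=O
F6 | step 5 | (2E)-3-bromo-2-methylprop-2-enal | O=C/C(C)=C/Br
F7 | step 5 | benzyl 3-chloro-4-methoxy-2-methyl-6-{[(1E)-2-methyl-3-oxoprop-1-en-1-yl]oxy}benzoate | O=C/C(C)=C/Oc1cc(OC)c(Cl)c(C)c1C(=O)OCc2ccccc2
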